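**Plan**

1. Retrosynthesis: the two acetates and the C12–C15 diene are removed first (C14=C15 and C12=C13 by Wittig reactions, C11–C12 by one-carbon homologation of a C11 aldehyde). The 6-acetoxy-7-ene is traced to a 7-en-6-one and then to a C6 silyl enol ether.
2. Enabling feature: ring B carries oxygen at C6 beside the ring-fusion carbon C5, and ring A meets it at the quaternary C10. The trans-decalin (C1–C10) is therefore a disguised 1,7,9-decatriene: C9=C10 with C11 as formyl group is the dienophile, C5=C6(OSi)–C7=C8 is the diene, C1–C4 is the tether. Bonds C5–C10 and C8–C9 are cut together.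
3. The open chain is cut at C7–C8 (aldol condensation with silyloxyacetaldehyde, bringing C8 and C17) and at C3–C4 (copper-catalysed Grignard addition to mesityl oxide, bringing C4–C7 and the gem-dimethyl group). C1–C3, C9–C11 and the C10 methyl come from geraniol.
4. Forward: chain assembly (steps 1–11); rings A and B together in step 12; then C12 (step 13), the enone (step 14), the diene (steps 15–17), C6 reduction and acetylation (steps 18–20).
5. Stereochemistry: C5, C9 and C10 arise in the catalyst-controlled endo cycloaddition of the (E)-enal. C6 comes from hydride attack anti to the C10 and axial C4 methyl groups. The 12E alkene comes from a stabilised ylide. C8 is set in step 12 and flattened in step 14.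

Key step: step 12

Assumption: the s-trans enal is taken to bind the (S)-configured catalyst in the formyl C–H···O mode known for 2-substituted acroleins, which leaves open the enal face leading to (5R,8R,9R,10R)-21. Should the sense prove opposite, the (R)-catalyst is used with no other change.

Atom numbers C1–C17 are those of the labdane skeleton of the target.

**Route**

Step 1
Reactants: 1 geraniol
Product: 2 geranyl tert-butyldimethylsilyl ether
Conditions: t-BuMe2SiCl, imidazole, CH2Cl2, 0 °C to rt
Reagents that add atoms: tert-butyldimethylsilyl chloride, CC(C)(C)[Si](C)(C)Cl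
Why: Silyl ether formation at the primary allylic alcohol masks the C11 oxygen as an ether that survives the later Grignard chemistry; no stereocentre is formed.

Step 2
Reactants: 2 geranyl tert-butyldimethylsilyl ether
Product: 4 (4E)-6-(tert-butyldimethylsilyloxy)-4-methylhex-4-en-1-ol, via aldehyde 3 (not isolated)
Conditions: O3 (1.0 equiv), CH2Cl2–MeOH, −78 °C; then NaBH4, −78 to 0 °C
Reagents that add atoms: ozone, [O-][O+]=O
Why: Ozonolysis with reductive work-up should cleave the electron-rich terminal trisubstituted alkene faster than the alkene deactivated by the allylic silyl ether, so that one equivalent of ozone gives the C3 alcohol and leaves the (E)-C9=C10 bond intact.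

Step 3
Reactants: 4 (4E)-6-(tert-butyldimethylsilyloxy)-4-methylhex-4-en-1-ol
Product: 5 (2E)-6-bromo-3-methylhex-2-enyl tert-butyldimethylsilyl ether
Conditions: CBr4, PPh3, CH2Cl2, 0 °C
Reagents that add atoms: carbon tetrabromide, BrC(Br)(Br)Br
Why: Appel bromination converts the primary alcohol into the bromide under near-neutral conditions that the allylic silyl ether tolerates.

Step 4
Reactants: 5 (2E)-6-bromo-3-methylhex-2-enyl tert-butyldimethylsilyl ether; 6 mesityl oxide
Product: 9 (8E)-10-(tert-butyldimethylsilyloxy)-4,4,8-trimethyldec-8-en-2-one, via Grignard reagent 7 (not isolated), via trimethylsilyl enol ether 8 (not isolated)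
Conditions: Mg, THF, 40 °C; then CuBr·SMe2 (10 mol%), Me3SiCl, 6, THF, −78 to −30 °C; then 1 M HCl, 0 °C, 10 min
Reagents that add atoms: none
Why: Copper-catalysed, Me3SiCl-accelerated conjugate addition of the primary Grignard reagent to the β,β-disubstituted enone (Kharasch-type 1,4-addition) forms the C3–C4 bond and the quaternary C4, and brief acid hydrolysis of the labile trimethylsilyl enol ether gives the methyl ketone.

Step 5
Reactants: 9 (8E)-10-(tert-butyldimethylsilyloxy)-4,4,8-trimethyldec-8-en-2-one
Product: 10 (8E)-10-hydroxy-4,4,8-trimethyldec-8-en-2-one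
Conditions: Bu4NF, THF, 0 °C to rt
Reagents that add atoms: none
Why: Fluoride-induced desilylation frees the C11 alcohol so that it can be carried on as an ester, the one protecting group that can later be removed beside a silyl enol ether.

Step 6
Reactants: 10 (8E)-10-hydroxy-4,4,8-trimethyldec-8-en-2-one
Product: 11 (2E)-3,7,7-trimethyl-9-oxodec-2-enyl pivalate
Conditions: t-BuCOCl, pyridine, DMAP (cat.), CH2Cl2, 0 °C to rt
Reagents that add atoms: pivaloyl chloride, CC(C)(C)C(Cl)=O
Why: Acylation gives a hindered ester without α-hydrogens that should withstand two lithium amide steps and be cleaved reductively at the end of the chain assembly.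

Step 7
Reactants: 11 (2E)-3,7,7-trimethyl-9-oxodec-2-enyl pivalate; 12 (tert-butyldimethylsilyloxy)acetaldehyde
Product: 14 (2E)-12-(tert-butyldimethylsilyloxy)-11-hydroxy-3,7,7-trimethyl-9-oxododec-2-enyl pivalate, via lithium enolate 13 (not isolated)
Conditions: LiN(i-Pr)2 (1.05 equiv), THF, −78 °C; then 12, −78 °C; aq. NH4Cl
Reagents that add atoms: none
Why: Kinetic deprotonation occurs at the methyl group and not at the neopentyl methylene, and the directed aldol addition forms C7–C8; the carbinol centre is formed without control and disappears in step 8.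

Step 8
Reactants: 14 (2E)-12-(tert-butyldimethylsilyloxy)-11-hydroxy-3,7,7-trimethyl-9-oxododec-2-enyl pivalate
Product: 16 (2E,10E)-12-(tert-butyldimethylsilyloxy)-3,7,7-trimethyl-9-oxododeca-2,10-dienyl pivalate, via mesylate 15 (not isolated)
Conditions: MeSO2Cl, Et3N, CH2Cl2, 0 °C; then DBU, 0 °C to rt
Reagents that add atoms: none
Why: Mesylation followed by base-induced E1cB elimination of the β-mesyloxy ketone should give the conjugated enone with the thermodynamically preferred (E)-geometry at C7=C8.

Step 9
Reactants: 16 (2E,10E)-12-(tert-butyldimethylsilyloxy)-3,7,7-trimethyl-9-oxododeca-2,10-dienyl pivalate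
Product: 18 (2E,8Z,10E)-9,12-bis(tert-butyldimethylsilyloxy)-3,7,7-trimethyldodeca-2,8,10-trienyl pivalate, via lithium dienolate 17 (not isolated)
Conditions: LiN(i-Pr)2 (1.1 equiv), THF, −78 °C; then t-BuMe2SiOTf, −78 °C; Et3N, aq. NaHCO3
Reagents that add atoms: tert-butyldimethylsilyl trifluoromethanesulfonate, CC(C)(C)[Si](C)(C)OS(=O)(=O)C(F)(F)F
Why: Kinetic α′-deprotonation at C5 (cross-conjugated dienolate formation, as known for isophorone) and O-silylation give the 2-siloxydiene, whose (Z)-enol ether geometry is expected because it keeps the quaternary C4 away from the vinyl group.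

Step 10
Reactants: 18 (2E,8Z,10E)-9,12-bis(tert-butyldimethylsilyloxy)-3,7,7-trimethyldodeca-2,8,10-trienyl pivalate
Product: 19 (2E,8Z,10E)-9,12-bis(tert-butyldimethylsilyloxy)-3,7,7-trimethyldodeca-2,8,10-trien-1-ol
Conditions: i-Bu2AlH (2.5 equiv), CH2Cl2, −78 °C; Rochelle salt
Reagents that add atoms: none
Why: Reductive ester cleavage with i-Bu2AlH at low temperature removes the pivalate under conditions in which the silyl dienol ether and the primary silyl ether are stable.

Step 11
Reactants: 19 (2E,8Z,10E)-9,12-bis(tert-butyldimethylsilyloxy)-3,7,7-trimethyldodeca-2,8,10-trien-1-ol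
Product: 20 (2E,8Z,10E)-9,12-bis(tert-butyldimethylsilyloxy)-3,7,7-trimethyldodeca-2,8,10-trienal
Conditions: activated MnO2 (20 equiv), CH2Cl2, rt
Reagents that add atoms: none
Why: Allylic oxidation with MnO2 is neutral and heterogeneous, so it should give the (E)-enal without E/Z isomerisation and without harm to the siloxydiene.

Step 12
Reactants: 20 (2E,8Z,10E)-9,12-bis(tert-butyldimethylsilyloxy)-3,7,7-trimethyldodeca-2,8,10-trienal
Product: 21 (1R,2R,4aR,8aR)-4-(tert-butyldimethylsilyloxy)-2-[(tert-butyldimethylsilyloxy)methyl]-5,5,8a-trimethyl-1,2,4a,5,6,7,8,8a-octahydronaphthalene-1-carbaldehyde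
Conditions: (S)-1-(2-methylphenyl)-3,3-diphenyltetrahydro-1H,3H-pyrrolo[1,2-c][1,3,2]oxazaborole (20 mol%), HN(SO2CF3)2 (18 mol%), CH2Cl2, 0.01 M, −78 to −20 °C; then Et3N
Reagents that add atoms: none
Why: Proposed new method: the boron-bound (E)-enal is attacked by the tethered 2-siloxydiene in a concerted but asynchronous [4+2] cycloaddition in which the electron-rich terminus C5 bonds to the enal β-carbon C10 ahead of C8–C9; the closest known reaction type is the cationic-oxazaborolidine-catalysed type 1 intramolecular Diels–Alder reaction of 2,7,9-trienals, which has not been shown for a β,β-disubstituted enal that sets a quaternary carbon. Ring B closes as the new cyclohexene by the cycloaddition itself (bonds C5–C10 and C8–C9), and ring A closes through the same C5–C10 bond as the C1–C4 tether folds into a chair in the exo position, helped by the gem-dimethyl group at C4. The cis relation of C11 to the C10 methyl follows from the (E)-enal geometry, the trans ring fusion at C5/C10 and the cis C8/C9 relation follow from the endo position of the catalyst-bound formyl group together with the (8Z,10E)-diene geometry, and the absolute sense follows from the enal face that the catalyst leaves open. The step needs endo over exo selectivity and clean facial discrimination, which the Lewis-acid-enhanced endo preference and the chair tether should secure, and it needs ring closure to outrun intermolecular Mukaiyama-type addition and desilylation, which high dilution and the absence of free HN(SO2CF3)2 should secure.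

Step 13
Reactants: 21 cycloadduct aldehyde
Product: 22 C11=C12 methyl enol ether of the cycloadduct (E/Z mixture)
Conditions: MeOCH2PPh3Cl, KN(SiMe3)2, THF, 0 °C; then 21, −78 to 0 °C
Reagents that add atoms: (methoxymethyl)triphenylphosphonium chloride, COC[P+](c1ccccc1)(c1ccccc1)c1ccccc1.[Cl-]
Why: Wittig methoxymethylenation of the hindered aldehyde adds C12 (one-carbon homologation); the silyl enol ether is inert to the ylide and fast olefination at low temperature should keep C9 from epimerising.

Step 14
Reactants: 22 C11=C12 methyl enol ether of the cycloadduct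
Product: 23 (5R,9S,10S)-17-(tert-butyldimethylsilyloxy)-7-en-6-one bearing the C11=C12 methyl enol ether
Conditions: Pd(OAc)2 (1.1 equiv), MeCN, rt
Reagents that add atoms: none
Why: Saegusa–Ito oxidation: the silyl enol ether transmetalates to a palladium enolate at C7 and syn β-hydride elimination of the C8 hydrogen gives the 7-en-6-one regiospecifically, since C5 has no β-hydrogen, while the methyl enol ether has no O–Si bond to transmetalate; the C8 stereocentre is removed.

Step 15
Reactants: 23 7-en-6-one methyl enol ether
Product: 25 (5R,9S,10S)-17-(tert-butyldimethylsilyloxy)-6-oxo-7-en-12-al, via acetoxymercurio aldehyde 24 (not isolated)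
Conditions: Hg(OAc)2, THF–H2O (10:1), 0 °C; then aq. KI
Reagents that add atoms: water, O
Why: Enol ether hydrolysis by oxymercuration and iodide-induced demercuration unmasks the C12 aldehyde under neutral conditions that spare the allylic silyl ether and the enone.

Step 16
Reactants: 25 keto aldehyde
Product: 26 (5R,9S,10S,12E)-17-(tert-butyldimethylsilyloxy)-13-methyl-6-oxo-7,12-dien-14-al
Conditions: Ph3P=C(CH3)CHO, toluene, 80 °C
Reagents that add atoms: 2-(triphenylphosphoranylidene)propanal, CC(C=O)=P(c1ccccc1)(c1ccccc1)c1ccccc1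
Why: Wittig olefination with the stabilised formyl ylide reacts only with the aldehyde, not with the hindered enone, and should give the (E)-trisubstituted C12=C13 enal as stabilised ylides do.

Step 17
Reactants: 26 enone enal
Product: 27 (5R,9S,10S,12E)-17-(tert-butyldimethylsilyloxy)labda-7,12,14-trien-6-one
Conditions: Ph3PCH3Br, KN(SiMe3)2, THF, 0 °C; then 26 (ylide 1.1 equiv), −78 to −20 °C
Reagents that add atoms: methyltriphenylphosphonium bromide, C[P+](c1ccccc1)(c1ccccc1)c1ccccc1.[Br-]
Why: Wittig methylenation at low temperature converts the unhindered enal into the terminal C14=C15 alkene much faster than the ylide can attack the hindered cross-conjugated C6 ketone.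

Step 18
Reactants: 27 trienone
Product: 28 (5R,6S,9S,10S,12E)-17-(tert-butyldimethylsilyloxy)labda-7,12,14-trien-6-ol
Conditions: NaBH4, CeCl3·7H2O, MeOH–THF, −40 °C
Reagents that add atoms: none
Why: Luche 1,2-reduction should deliver hydride to C6 from the face opposite the C10 methyl and the axial C4 methyl, which gives the axial alcohol with OH cis to the C10 methyl (6S) and leaves the diene untouched.

Step 19
Reactants: 28 silyl ether alcohol
Product: 29 (5R,6S,9S,10S,12E)-labda-7,12,14-triene-6,17-diol
Conditions: Bu4NF, THF, 0 °C to rt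
Reagents that add atoms: none
Why: Fluoride-mediated desilylation frees the primary C17 alcohol without affecting the triene or the allylic alcohol.

Step 20
Reactants: 29 diol
Product: 30 (5R,6S,9S,10S,12E)-labda-7,12,14-triene-6,17-diyl diacetate
Conditions: Ac2O, pyridine, DMAP (cat.), rt
Reagents that add atoms: acetic anhydride, CC(=O)OC(C)=O
Why: Acetylation under nucleophilic catalysis esterifies both the primary and the hindered axial secondary alcohol and should give the target.

**Compound list**

1 | geraniol, (2E)-3,7-dimethylocta-2,6-dien-1-ol | CC(C)=CCC/C(C)=C/CO | starting material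
2 | geranyl tert-butyldimethylsilyl ether | CC(C)=CCC/C(C)=C/CO[Si](C)(C)C(C)(C)C | intermediate
3 | (4E)-6-(tert-butyldimethylsilyloxy)-4-methylhex-4-enal | O=CCC/C(C)=C/CO[Si](C)(C)C(C)(C)C | intermediate
4 | (4E)-6-(tert-butyldimethylsilyloxy)-4-methylhex-4-en-1-ol | OCCC/C(C)=C/CO[Si](C)(C)C(C)(C)C | intermediate
5 | (2E)-6-bromo-3-methylhex-2-enyl tert-butyldimethylsilyl ether | BrCCC/C(C)=C/CO[Si](C)(C)C(C)(C)C | intermediate
6 | mesityl oxide, 4-methylpent-3-en-2-one | CC(=O)C=C(C)C | starting material
7 | Grignard reagent from 5, alkylmagnesium bromide | Br[Mg]CCC/C(C)=C/CO[Si](C)(C)C(C)(C)C | intermediate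
8 | trimethylsilyl enol ether of 9 (C5=C6, geometry not defined) | CC(O[Si](C)(C)C)=CC(C)(C)CCC/C(C)=C/CO[Si](C)(C)C(C)(C)C | intermediate
9 | (8E)-10-(tert-butyldimethylsilyloxy)-4,4,8-trimethyldec-8-en-2-one | CC(=O)CC(C)(C)CCC/C(C)=C/CO[Si](C)(C)C(C)(C)C | intermediate
10 | (8E)-10-hydroxy-4,4,8-trimethyldec-8-en-2-one | CC(=O)CC(C)(C)CCC/C(C)=C/CO | intermediate
11 | (2E)-3,7,7-trimethyl-9-oxodec-2-enyl pivalate | CC(=O)CC(C)(C)CCC/C(C)=C/COC(=O)C(C)(C)C | intermediate
12 | (tert-butyldimethylsilyloxy)acetaldehyde | O=CCO[Si](C)(C)C(C)(C)C | starting material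
13 | lithium enolate of 11 on the methyl side | C=C(O[Li])CC(C)(C)CCC/C(C)=C/COC(=O)C(C)(C)C | intermediate
14 | (2E)-12-(tert-butyldimethylsilyloxy)-11-hydroxy-3,7,7-trimethyl-9-oxododec-2-enyl pivalate, racemic at the carbinol carbon | CC(C)(C)C(=O)OC/C=C(\C)CCCC(C)(C)CC(=O)CC(O)CO[Si](C)(C)C(C)(C)C | intermediate
15 | methanesulfonate of 14 | CC(C)(C)C(=O)OC/C=C(\C)CCCC(C)(C)CC(=O)CC(OS(C)(=O)=O)CO[Si](C)(C)C(C)(C)C | intermediate
16 | (2E,10E)-12-(tert-butyldimethylsilyloxy)-3,7,7-trimethyl-9-oxododeca-2,10-dienyl pivalate | CC(C)(C)C(=O)OC/C=C(\C)CCCC(C)(C)CC(=O)/C=C/CO[Si](C)(C)C(C)(C)C | intermediate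
17 | lithium (8Z,10E)-dienolate of 16 | CC(C)(C)C(=O)OC/C=C(\C)CCCC(C)(C)/C=C(O[Li])/C=C/CO[Si](C)(C)C(C)(C)C | intermediate
18 | (2E,8Z,10E)-9,12-bis(tert-butyldimethylsilyloxy)-3,7,7-trimethyldodeca-2,8,10-trienyl pivalate | CC(C)(C)C(=O)OC/C=C(\C)CCCC(C)(C)/C=C(O[Si](C)(C)C(C)(C)C)/C=C/CO[Si](C)(C)C(C)(C)C | intermediate
19 | (2E,8Z,10E)-9,12-bis(tert-butyldimethylsilyloxy)-3,7,7-trimethyldodeca-2,8,10-trien-1-ol | OC/C=C(\C)CCCC(C)(C)/C=C(O[Si](C)(C)C(C)(C)C)/C=C/CO[Si](C)(C)C(C)(C)C | intermediate
20 | (2E,8Z,10E)-9,12-bis(tert-butyldimethylsilyloxy)-3,7,7-trimethyldodeca-2,8,10-trienal, the cycloaddition precursor | O=C/C=C(\C)CCCC(C)(C)/C=C(O[Si](C)(C)C(C)(C)C)/C=C/CO[Si](C)(C)C(C)(C)C | intermediate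
21 | trans-fused cycloadduct, (5R,8R,9R,10R): C11 aldehyde on C9 cis to the C10 methyl, CH2OSi on C8 cis to the aldehyde, C6=C7 silyl enol ether, 5-H trans to the C10 methyl | O=C[C@@H]1[C@H](CO[Si](C)(C)C(C)(C)C)C=C(O[Si](C)(C)C(C)(C)C)[C@@H]2C(C)(C)CCC[C@@]12C | intermediate
22 | methyl enol ether from 21 (C9–CH=CH–OMe, E/Z mixture; ring stereocentres as in 21) | COC=C[C@@H]1[C@H](CO[Si](C)(C)C(C)(C)C)C=C(O[Si](C)(C)C(C)(C)C)[C@@H]2C(C)(C)CCC[C@@]12C | intermediate
23 | (5R,9S,10S)-7-en-6-one with C8–CH2OSi and the C9 methyl enol ether side chain | COC=C[C@@H]1C(CO[Si](C)(C)C(C)(C)C)=CC(=O)[C@@H]2C(C)(C)CCC[C@@]12C | intermediate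
24 | α-(acetoxymercurio) aldehyde from 23 (mercury on C11, configuration there not defined) | O=CC([Hg]OC(C)=O)[C@@H]1C(CO[Si](C)(C)C(C)(C)C)=CC(=O)[C@@H]2C(C)(C)CCC[C@@]12C | intermediate
25 | (5R,9S,10S)-7-en-6-one with C8–CH2OSi and a C9–CH2–CHO side chain (C12 aldehyde) | O=CC[C@@H]1C(CO[Si](C)(C)C(C)(C)C)=CC(=O)[C@@H]2C(C)(C)CCC[C@@]12C | intermediate
26 | (5R,9S,10S,12E)-7-en-6-one with the C9–CH2–CH=C(CH3)–CHO side chain | O=C/C(C)=C/C[C@@H]1C(CO[Si](C)(C)C(C)(C)C)=CC(=O)[C@@H]2C(C)(C)CCC[C@@]12C | intermediate
27 | (5R,9S,10S,12E)-17-(tert-butyldimethylsilyloxy)labda-7,12,14-trien-6-one | C=C/C(C)=C/C[C@@H]1C(CO[Si](C)(C)C(C)(C)C)=CC(=O)[C@@H]2C(C)(C)CCC[C@@]12C | intermediate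
28 | (5R,6S,9S,10S,12E)-17-(tert-butyldimethylsilyloxy)labda-7,12,14-trien-6-ol, OH cis to the C10 methyl | C=C/C(C)=C/C[C@@H]1C(CO[Si](C)(C)C(C)(C)C)=C[C@H](O)[C@@H]2C(C)(C)CCC[C@@]12C | intermediate
29 | (5R,6S,9S,10S,12E)-labda-7,12,14-triene-6,17-diol | C=C/C(C)=C/C[C@@H]1C(CO)=C[C@H](O)[C@@H]2C(C)(C)CCC[C@@]12C | intermediate
30 | (5R,6S,9S,10S,12E)-labda-7,12,14-triene-6,17-diyl diacetate | C=C/C(C)=C/C[C@@H]1C(COC(C)=O)=C[C@H](OC(C)=O)[C@@H]2C(C)(C)CCC[C@@]12C | target

**Step count**

Total: 20 steps. Longest linear sequence: 20 steps (1 to 30); 6 and 12 are purchased.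

**Steps most likely to fail**

1. Step 12 (proposed new method). The bulky boron Lewis acid may activate the β,β-disubstituted enal too weakly for bond formation at the neopentyl diene terminus, so that desilylation of the diene or open-chain Mukaiyama–Michael addition takes over; the two enal faces may also be poorly distinguished. Fallback: setting out from 20, the same cycloaddition is promoted by the achiral Lewis acid Me2AlCl (1.1 equiv, CH2Cl2, −78 to −20 °C), a known way to run type 1 intramolecular Diels–Alder reactions of trienals. This would give 21 as a racemate, that is, together with its mirror image, the ent-cycloadduct F1. Compound 21 is separated from F1 by preparative chromatography on a chiral stationary phase, and the route is rejoined at 21.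

2. Step 14. Divalent palladium may also attack the electron-rich methyl enol ether (acetoxypalladation or oxidation), or the skipped alkenes of the product may move into conjugation. Fallback: setting out from 22, both enol ethers are hydrolysed (0.5 M HCl, THF, 0 °C) to the keto aldehyde F2. The side chain is then completed first by the two Wittig reactions of steps 16 and 17, which would give the keto enal F3 and then the keto triene F4; the saturated, hindered C6 ketone should not react. The C7=C8 bond is finally introduced without palladium by Mukaiyama dehydrogenation (LiN(i-Pr)2, THF, −78 °C, kinetic enolate at the C7 methylene; then N-tert-butylbenzenesulfinimidoyl chloride), which returns to the route at 27.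

3. Step 2. Over-oxidation may occur, because the second trisubstituted alkene is only moderately deactivated by the allylic silyl ether and may be cleaved before the first is consumed. Fallback: setting out from 2, the terminal alkene is epoxidised selectively with mCPBA (CH2Cl2, −20 °C) to the 6,7-epoxide F5. The epoxide is cleaved with H5IO6 (THF–Et2O, 0 °C) to aldehyde 3, and NaBH4 reduction returns to the route at 4.

**Further compounds**

F1 | step 12 | ent-cycloadduct, mirror image of 21, (5S,8S,9S,10S) | O=C[C@H]1[C@@H](CO[Si](C)(C)C(C)(C)C)C=C(O[Si](C)(C)C(C)(C)C)[C@H]2C(C)(C)CCC[C@]12C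
F2 | step 14 | keto aldehyde: saturated C6 ketone with C8–CH2OSi and C9–CH2–CHO, ring stereocentres as in 21 | O=CC[C@@H]1[C@H](CO[Si](C)(C)C(C)(C)C)CC(=O)[C@@H]2C(C)(C)CCC[C@@]12C
F3 | step 14 | keto enal: saturated C6 ketone with the (12E)-C9–CH2–CH=C(CH3)–CHO side chain | O=C/C(C)=C/C[C@@H]1[C@H](CO[Si](C)(C)C(C)(C)C)CC(=O)[C@@H]2C(C)(C)CCC[C@@]12C
F4 | step 14 | keto triene: 7,8-dihydro derivative of 27 | C=C/C(C)=C/C[C@@H]1[C@H](CO[Si](C)(C)C(C)(C)C)CC(=O)[C@@H]2C(C)(C)CCC[C@@]12C
F5 | step 2 | 6,7-epoxide of geranyl tert-butyldimethylsilyl ether (racemic) | CC1(C)OC1CC/C(C)=C/CO[Si](C)(C)C(C)(C)C
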